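**Plan** (drimane numbering: ring A = C-1 to C-5 and C-10, ring B = C-5 to C-10, C-11 on C-9, C-12 on C-8; β = face of the C-10 methyl)

- Retrosynthesis cuts, in order: the trienoate C-2′=C-3′ alkene (phosphonoacetate olefination); the C-8–H and C-9–H bonds (back to a C-8=C-9 maleic anhydride, a temporary ring); C-7–C-8 and C-5–C-10 together; then C-9=C-10 (Knoevenagel) and C-3–C-4 (conjugate addition).
- Enabling feature: the oxygenated C-6 lies between C-5 and C-7, and the carboxyl-bearing C-9 lies between C-10 and C-8 (which bears C-12). A C-6 methyl ketone facing a C-10=C-9(CO2R)–C-8(=O)–CO2R unit makes ring B a latent Robinson cyclohexenone whose Michael bond C-5–C-10 is also the bond that closes ring A.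
- Forward: an open chain (mesityl oxide, a ketal-bearing Grignard reagent, dibenzyl oxaloacetate) is folded in one operation, ring A first (C-5 to C-10), then ring B (C-7 to C-8).
- Stereochemistry: C-10 from a chiral phosphoric acid in the key step; C-5 by equilibration to the trans-decalin; C-6 by α-face hydride delivery; C-8 and C-9 by α-face cis-hydrogenation of the planar anhydride; the (2E,4E,6E)-ester by a late E-selective olefination.

Key step: step 4

Assumption: the sense of induction of the chiral phosphoric acid in step 4 cannot be assigned beforehand; the (R)-acid is written and the (S)-acid would be used if the opposite face of C-10 is delivered.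

**Step 1**
Reactants: 1 4-methylpent-3-en-2-one (mesityl oxide); 2 2-(3-chloropropyl)-2-methyl-1,3-dioxolane
Product: 5 4,4-dimethylnonane-2,8-dione, via Grignard reagent 3 (not isolated), via silyl enol ether ketal 4 (not isolated)
Conditions: 2, Mg, THF, reflux; then CuBr·SMe2 (10 mol %), Me3SiCl, 1, THF, −40 °C; then 1 M aq. HCl, THF, rt
Reagents that add atoms: water, O
Why: Copper-catalysed conjugate addition of the Grignard reagent to the β,β-disubstituted enone (accelerated by the silyl chloride) should build the quaternary C-4, and the acid work-up hydrolyses both the silyl enol ether and the dioxolane; no stereocentre is formed.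

**Step 2**
Reactants: 6 dibenzyl oxalate; 7 benzyl acetate
Product: 8 dibenzyl 2-oxobutanedioate (dibenzyl oxaloacetate)
Conditions: 7, LiN(SiMe3)2 (2.1 equiv), THF, −78 °C; then 6, −78 → 0 °C; aq. HCl
Reagents that add atoms: none
Why: Crossed Claisen condensation of the lithium enolate of benzyl acetate with the non-enolisable oxalate should give the β-keto diester, the second equivalent of base being taken up by the acidic product; no stereocentre is formed.

**Step 3**
Reactants: 5 4,4-dimethylnonane-2,8-dione; 8 dibenzyl 2-oxobutanedioate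
Product: 9 dibenzyl 2-(6,6-dimethyl-8-oxononan-2-ylidene)-3-oxobutanedioate (E/Z mixture)
Conditions: TiCl4 (2.2 equiv), pyridine (4.5 equiv), THF, 0 °C → rt
Reagents that add atoms: none
Why: TiCl4/pyridine Knoevenagel condensation of the fully enolised (hence not self-condensing) titanium enolate of 8 should occur at the unhindered C-8 carbonyl of 5, the C-2 carbonyl being shielded by its neopentyl flank (rule of six); alkene geometry and enol tautomers are immaterial because they interconvert under the acid of step 4.

**Step 4**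
Reactants: 9 dibenzyl 2-(6,6-dimethyl-8-oxononan-2-ylidene)-3-oxobutanedioate
Product: 12 dibenzyl (1S,4aS,8aS)-5,5,8a-trimethyl-4-oxo-1,4,4a,5,6,7,8,8a-octahydronaphthalene-1,2-dicarboxylate (the 6-oxodrim-7-ene-11,12-dioate; 9α-ester drawn), via Michael adduct 10 (not isolated), via aldol 11 (not isolated)
Conditions: (R)-3,3′-bis(2,4,6-triisopropylphenyl)-1,1′-binaphthyl-2,2′-diyl hydrogen phosphate (10 mol %), toluene (0.02 M), 60 °C
Reagents that add atoms: none
Why: Proposed new method: the phosphoric acid should bind the α-keto ester of the alkylidene oxaloacetate through its acidic OH and the hydroxyl of the more substituted (C-5) enol of the methyl ketone through its phosphoryl oxygen, so that C-5 adds to the β-carbon C-10 in an ene-like conjugate addition to give diketone 10, whose C-7 enol then attacks the C-8 keto group and loses water to give the enone (Michael addition then aldol condensation, an intramolecular Robinson annulation). The closest known reaction type is chiral-phosphoric-acid enol catalysis, in which ketones add through their more substituted enol to enones and the adducts are closed to cyclohexenones by acid; new here are the tetrasubstituted doubly activated acceptor, the intramolecular mode and the creation of the stereocentre on the acceptor carbon. Ring A closes in the 6-(enolexo)-exo-trig mode (C-5 to C-10) and ring B in the 6-(enolendo)-exo-trig mode (C-7 to C-8). C-10 is controlled by the catalyst, which selects one face of the C-9=C-10 alkene in a chair-like closure with the C-10 methyl axial; C-5 should end trans to that methyl (5α-H) because it stays enolisable next to the C-6 ketone and the trans-fused decalone is the more stable; C-9 settles thermodynamically (9α-ester expected, either epimer serves) and is erased in step 5. Regioselectivity follows from ring size (C-5 on C-10 and C-7 on C-8 each give a six-membered ring, the crossed alternatives eight- or ten-membered ones), and the water set free is left in the flask so that hemiketal and 4H-pyran forms stay reversible. No achiral acid is added, so that even if the first addition is reversible the second closure is still under catalyst control.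

**Step 5**
Reactants: 12 dibenzyl (1S,4aS,8aS)-5,5,8a-trimethyl-4-oxo-1,4,4a,5,6,7,8,8a-octahydronaphthalene-1,2-dicarboxylate
Product: 15 dibenzyl (4R,4aS,8aS)-4-hydroxy-5,5,8a-trimethyl-3,4,4a,5,6,7,8,8a-octahydronaphthalene-1,2-dicarboxylate (6β-hydroxy, C-8=C-9 alkene), via potassium dienolate 13 (not isolated), via deconjugated enone 14 (not isolated)
Conditions: potassium tert-butoxide (1.05 equiv), THF, −78 °C; AcOH (1.1 equiv), −78 °C; then CeCl3·7H2O, NaBH4, MeOH, −78 → −40 °C
Reagents that add atoms: none
Why: Deprotonation at the doubly activated C-9 gives the extended enolate, whose kinetic protonation at the α-carbon C-7 (deconjugative protonation) should move the alkene to C-8=C-9 and erase C-9; Luche reduction then delivers hydride to the C-6 ketone from the α-face, the β-face being blocked by the axial methyls on C-10 and C-4, to set the axial 6β-alcohol (6R).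

**Step 6**
Reactants: 15 dibenzyl (4R,4aS,8aS)-4-hydroxy-5,5,8a-trimethyl-3,4,4a,5,6,7,8,8a-octahydronaphthalene-1,2-dicarboxylate; 16 (diethoxyphosphoryl)acetic acid
Product: 17 dibenzyl (4R,4aS,8aS)-4-{[(diethoxyphosphoryl)acetyl]oxy}-5,5,8a-trimethyl-3,4,4a,5,6,7,8,8a-octahydronaphthalene-1,2-dicarboxylate
Conditions: 16 (1.5 equiv), N,N′-dicyclohexylcarbodiimide, 4-(dimethylamino)pyridine (0.2 equiv), CH2Cl2, 0 °C → rt
Reagents that add atoms: none
Why: Steglich esterification of the hindered axial alcohol with a small unbranched acid should install a hydrogenation-stable placeholder for the trienoate that also blocks O-6 against later lactonisation onto C-12; no stereocentre is touched.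

**Step 7**
Reactants: 17 dibenzyl (4R,4aS,8aS)-4-{[(diethoxyphosphoryl)acetyl]oxy}-5,5,8a-trimethyl-3,4,4a,5,6,7,8,8a-octahydronaphthalene-1,2-dicarboxylate
Product: 21 (1S,2S,4R,4aS,8aS)-4-{[(diethoxyphosphoryl)acetyl]oxy}-5,5,8a-trimethyldecahydronaphthalene-1,2-dicarboxylic acid, via maleic diacid 18 (not isolated), via maleic anhydride 19 (not isolated), via cis-anhydride 20 (not isolated)
Conditions: H2 (1 → 40 bar), Pd/C (10 wt % Pd), EtOAc, 25 → 50 °C; then THF–H2O (4:1), 40 °C
Reagents that add atoms: water, O
Why: Hydrogenolysis of both benzyl esters gives the dialkylmaleic acid, which is expected to close to the maleic anhydride (a temporary ring that flattens and activates the tetrasubstituted alkene), and heterogeneous hydrogenation should then add both hydrogens from the α-face, opposite the axial C-10 methyl and the 6β-acyloxy group, setting 8α-H and 9α-H (both carboxyls β and cis; 8S, 9S) before water opens the cis-anhydride.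

**Step 8**
Reactants: 21 (1S,2S,4R,4aS,8aS)-4-{[(diethoxyphosphoryl)acetyl]oxy}-5,5,8a-trimethyldecahydronaphthalene-1,2-dicarboxylic acid; 22 (2E,4E)-hexa-2,4-dienal
Product: 23 (1S,2S,4R,4aS,8aS)-5,5,8a-trimethyl-4-{[(2E,4E,6E)-octa-2,4,6-trienoyl]oxy}decahydronaphthalene-1,2-dicarboxylic acid (CNP0462207.1)
Conditions: 22 (1.5 equiv), LiCl, 1,8-diazabicyclo[5.4.0]undec-7-ene (3.5 equiv), MeCN, 0 °C → rt; then aq. HCl to pH 2–3
Reagents that add atoms: none
Why: Horner–Wadsworth–Emmons olefination under LiCl/amine conditions should form the new C-2′=C-3′ alkene with E geometry, while the two carboxylates are spectators and, as carboxylates, shield C-8 and C-9 from epimerisation.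

**Compound list**

1 | 4-methylpent-3-en-2-one (mesityl oxide) | CC(=O)C=C(C)C | starting material
2 | 2-(3-chloropropyl)-2-methyl-1,3-dioxolane | CC1(CCCCl)OCCO1 | starting material
3 | [3-(2-methyl-1,3-dioxolan-2-yl)propyl]magnesium chloride | CC1(CCC[Mg]Cl)OCCO1 | intermediate
4 | {[4,4-dimethyl-7-(2-methyl-1,3-dioxolan-2-yl)hept-2-en-2-yl]oxy}trimethylsilane | CC(O[Si](C)(C)C)=CC(C)(C)CCCC1(C)OCCO1 | intermediate
5 | 4,4-dimethylnonane-2,8-dione | CC(=O)CC(C)(C)CCCC(C)=O | intermediate
6 | dibenzyl oxalate | O=C(OCc1ccccc1)C(=O)OCc1ccccc1 | starting material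
7 | benzyl acetate | CC(=O)OCc1ccccc1 | starting material
8 | dibenzyl 2-oxobutanedioate | O=C(OCc1ccccc1)CC(=O)C(=O)OCc1ccccc1 | intermediate
9 | dibenzyl 2-(6,6-dimethyl-8-oxononan-2-ylidene)-3-oxobutanedioate (E/Z mixture) | CC(=O)CC(C)(C)CCCC(C)=C(C(=O)OCc1ccccc1)C(=O)C(=O)OCc1ccccc1 | intermediate
10 | dibenzyl 2-[(1S,2S)-2-acetyl-1,3,3-trimethylcyclohexyl]-3-oxobutanedioate (C-2 of the diester epimeric/enolised) | O=C(OCc1ccccc1)C(=O)C(C(=O)OCc1ccccc1)[C@@]2(C)CCCC(C)(C)[C@@H]2C(C)=O | intermediate
11 | dibenzyl (4aS,8aS)-2-hydroxy-5,5,8a-trimethyl-4-oxodecahydronaphthalene-1,2-dicarboxylate (C-1 and C-2 epimers) | O=C1CC(O)(C(=O)OCc3ccccc3)C(C(=O)OCc3ccccc3)[C@@]2(C)CCCC(C)(C)[C@H]12 | intermediate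
12 | dibenzyl (1S,4aS,8aS)-5,5,8a-trimethyl-4-oxo-1,4,4a,5,6,7,8,8a-octahydronaphthalene-1,2-dicarboxylate | O=C1C=C(C(=O)OCc3ccccc3)[C@@H](C(=O)OCc3ccccc3)[C@@]2(C)CCCC(C)(C)[C@H]12 | intermediate
13 | potassium (4aS,8aS)-1,2-bis(benzyloxycarbonyl)-5,5,8a-trimethyl-4a,5,6,7,8,8a-hexahydronaphthalen-4-olate | [K+].[O-]C1=CC(C(=O)OCc3ccccc3)=C(C(=O)OCc3ccccc3)[C@@]2(C)CCCC(C)(C)[C@H]12 | intermediate
14 | dibenzyl (4aS,8aS)-5,5,8a-trimethyl-4-oxo-3,4,4a,5,6,7,8,8a-octahydronaphthalene-1,2-dicarboxylate | O=C1CC(C(=O)OCc3ccccc3)=C(C(=O)OCc3ccccc3)[C@@]2(C)CCCC(C)(C)[C@H]12 | intermediate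
15 | dibenzyl (4R,4aS,8aS)-4-hydroxy-5,5,8a-trimethyl-3,4,4a,5,6,7,8,8a-octahydronaphthalene-1,2-dicarboxylate | O[C@@H]1CC(C(=O)OCc3ccccc3)=C(C(=O)OCc3ccccc3)[C@@]2(C)CCCC(C)(C)[C@H]12 | intermediate
16 | (diethoxyphosphoryl)acetic acid | CCOP(=O)(CC(=O)O)OCC | starting material
17 | dibenzyl (4R,4aS,8aS)-4-{[(diethoxyphosphoryl)acetyl]oxy}-5,5,8a-trimethyl-3,4,4a,5,6,7,8,8a-octahydronaphthalene-1,2-dicarboxylate | CCOP(=O)(OCC)CC(=O)O[C@@H]1CC(C(=O)OCc3ccccc3)=C(C(=O)OCc3ccccc3)[C@@]2(C)CCCC(C)(C)[C@H]12 | intermediate
18 | (4R,4aS,8aS)-4-{[(diethoxyphosphoryl)acetyl]oxy}-5,5,8a-trimethyl-3,4,4a,5,6,7,8,8a-octahydronaphthalene-1,2-dicarboxylic acid | CCOP(=O)(OCC)CC(=O)O[C@@H]1CC(C(=O)O)=C(C(=O)O)[C@@]2(C)CCCC(C)(C)[C@H]12 | intermediate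
19 | cyclic anhydride of 18 (C-8=C-9 maleic anhydride fused to ring B; 6β-acyloxy, 5α-H, 10β-methyl) | CCOP(=O)(OCC)CC(=O)O[C@@H]1CC3=C(C(=O)OC3=O)[C@@]2(C)CCCC(C)(C)[C@H]12 | intermediate
20 | cis-fused saturated anhydride (8α-H, 9α-H; cyclic anhydride of 21) | CCOP(=O)(OCC)CC(=O)O[C@@H]1C[C@H](C(=O)O3)[C@H](C3=O)[C@@]2(C)CCCC(C)(C)[C@H]12 | intermediate
21 | (1S,2S,4R,4aS,8aS)-4-{[(diethoxyphosphoryl)acetyl]oxy}-5,5,8a-trimethyldecahydronaphthalene-1,2-dicarboxylic acid | CCOP(=O)(OCC)CC(=O)O[C@@H]1C[C@H](C(=O)O)[C@H](C(=O)O)[C@@]2(C)CCCC(C)(C)[C@H]12 | intermediate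
22 | (2E,4E)-hexa-2,4-dienal | C/C=C/C=C/C=O | starting material
23 | (1S,2S,4R,4aS,8aS)-5,5,8a-trimethyl-4-{[(2E,4E,6E)-octa-2,4,6-trienoyl]oxy}decahydronaphthalene-1,2-dicarboxylic acid | C/C=C/C=C/C=C/C(=O)O[C@@H]1C[C@H](C(=O)O)[C@H](C(=O)O)[C@@]2(C)CCCC(C)(C)[C@H]12 | target

**Step count and risks**

Total steps: 8. Longest linear sequence: 7 (steps 1, 3, 4, 5, 6, 7, 8); step 2 is a one-step side branch.

Steps most likely to fail:

1. Step 4 (Proposed new method). The enol of the neopentyl-flanked ketone may add too slowly to the tetrasubstituted acceptor, the acid may discriminate the two faces of C-10 poorly, or a reversible first addition may erode the selectivity. Fallback, setting out from 9 and returning at 12: the two closures would be run with an achiral sulfonic acid (p-toluenesulfonic acid monohydrate, toluene, 80 °C; acid-catalysed Robinson-type annulation). This should give racemic material, that is 12 together with its enantiomer, dibenzyl (1R,4aR,8aR)-5,5,8a-trimethyl-4-oxo-1,4,4a,5,6,7,8,8a-octahydronaphthalene-1,2-dicarboxylate F1. The two would be separated by preparative chromatography on a chiral stationary phase (cellulose tris(3,5-dimethylphenylcarbamate)), and 12 continues in step 5.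

2. Step 3. The oxaloacetate may self-condense, the condensation may occur in part at the hindered carbonyl, or the diketone may aldolise under the titanium conditions. Fallback, setting out from 5 and returning at 9:
   - The unhindered ketone of 5 would be olefinated with benzyl (triphenylphosphoranylidene)acetate (toluene, reflux; Wittig reaction) to benzyl 3,7,7-trimethyl-9-oxodec-2-enoate F2.
   - The remaining ketone would be masked with ethylene glycol (p-toluenesulfonic acid, benzene, reflux) as benzyl 3,7,7-trimethyl-8-(2-methyl-1,3-dioxolan-2-yl)oct-2-enoate F3.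
   - Deprotonation to the dienolate (lithium diisopropylamide, 2 equiv, THF, −78 °C) and α-acylation with 6 (crossed Claisen condensation) should give dibenzyl 2-[6,6-dimethyl-7-(2-methyl-1,3-dioxolan-2-yl)hept-1-en-2-yl]-3-oxobutanedioate F4.
   - Aqueous acid (1 M HCl, THF, rt) would remove the dioxolane and bring the double bond into conjugation to give 9.

3. Step 7. The tetrasubstituted alkene may not take up hydrogen, or the double bond may migrate on the metal with hydrogenolytic loss of the C-6 oxygen. Fallback, setting out from 17 and returning at 21: hydrogenolysis alone (H2, 1 bar, Pd/C, EtOAc, rt) would be stopped at the maleic anhydride 19, which is isolated. Dissolving-metal conjugate reduction (Zn, AcOH, 60 °C) should then give the cis-anhydride 20 by protonation of both carbons from the open α-face, and hydrolysis (THF–H2O) gives 21. No compound outside the list arises (entry F0).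

**Further compounds**

F1 | step 4 | dibenzyl (1R,4aR,8aR)-5,5,8a-trimethyl-4-oxo-1,4,4a,5,6,7,8,8a-octahydronaphthalene-1,2-dicarboxylate (enantiomer of 12) | O=C1C=C(C(=O)OCc3ccccc3)[C@H](C(=O)OCc3ccccc3)[C@]2(C)CCCC(C)(C)[C@@H]12
F2 | step 3 | benzyl 3,7,7-trimethyl-9-oxodec-2-enoate | CC(=O)CC(C)(C)CCCC(C)=CC(=O)OCc1ccccc1
F3 | step 3 | benzyl 3,7,7-trimethyl-8-(2-methyl-1,3-dioxolan-2-yl)oct-2-enoate | CC1(CC(C)(C)CCCC(C)=CC(=O)OCc2ccccc2)OCCO1
F4 | step 3 | dibenzyl 2-[6,6-dimethyl-7-(2-methyl-1,3-dioxolan-2-yl)hept-1-en-2-yl]-3-oxobutanedioate | CC1(CC(C)(C)CCCC(=C)C(C(=O)OCc2ccccc2)C(=O)C(=O)OCc2ccccc2)OCCO1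
F0 | step 7 | none | none
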